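## The problem

The target 19 is an unsymmetrical biflavone. An acacetin unit (4'-methoxy B ring) is bonded through C6 to C8'' of an apigenin unit (4'''-hydroxy B ring), so the halves share the 5,7-dioxygenated chromone skeleton and differ only in one O-methyl group and in the carbon used for the link. The only bond between the halves, C6–C8'', lies between four oxygen-bearing carbons (C5, C7, C7'' and C8a''). Any coupling that makes it is therefore tetra-ortho-substituted and electron-rich on both sides. There are no stereocentres. The hindered axis is a possible stereogenic element, but no axial configuration is specified, so nothing has to be controlled or relayed. Five phenols must be liberated at the end while the 4'-methyl ether stays, which rules out strong Lewis-acid dealkylation and points to benzyl ethers and hydrogenolysis. On the way, benzyl ethers peri to a chromone carbonyl are acid-labile, the chromone rings open in hot hydroxide, and a 3-aryloxyacrylic acid loses CO2 on heating. Ring A of the apigenin half is a phloroglucinol with two nucleophilic CH positions, C4a'' and C6'', which an untethered acylation cannot be trusted to tell apart. The feature that solves this is that the oxygen on C8a'' (the future O1'') has only two ortho carbons: C8'', which is the axis carbon, and C4a''. An acyl carbon held through that oxygen can therefore reach C4a'' and nothing else, and C4a'' is ortho to two oxygens and para to a third.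

## Retrosynthesis

**19 from 18.** The five benzylic C–O bonds are cut. Benzyl is preferred to methyl or silyl because hydrogenolysis leaves the 4'-methyl ether and both chromones alone, whereas any reagent that cleaves aryl methyl ethers would also attack the one that must stay. The precursor 18 is the complete skeleton, and the forward step only has to be a clean fivefold hydrogenolysis.

**18 from 16 (through 17).** The C4''–C4a'' bond is cut, which opens ring C of the apigenin half to the (Z)-3-aryloxy-3-arylacrylic acid 16. The neighbouring cuts (O1''–C2'', C2''–C3'' or C3''–C4'') all require a C-acyl group already placed on C4a'', and putting it there by untethered acylation raises the C4a''/C6'' question. Here the carbonyl carbon is delivered through O1'', so the question does not arise. The precursor has one ring fewer and carries the three-carbon unit on oxygen only. The forward step needs an activation mild enough for five benzyl ethers, here the mixed anhydride 17, and the geometry that places the aryloxy group and the carboxyl cis.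

**16 from 14, and 14 from 10 and 13.** The ester is unmasked by hydrolysis, and the O1''–C2'' bond is cut to the phenol 10 and the alkynoate 13. Phenol 10 has exactly one free hydroxyl, so no selectivity among oxygens is needed. Anti addition across the triple bond should place oxygen and ester cis, which is the geometry the closure needs. The forward reaction has to overcome an acceptor deactivated by its para-benzyloxy group and a phenol that sits next to the axis.

**13 from 11.** The bond between the alkyne carbon and the ester carbonyl is cut, which leads to the purchasable terminal alkyne 11. This is one step of acetylide acylation.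

**10 from 9, and 9 from 4 and 8.** Acetal cleavage frees the tethering oxygen, and the C6–C8'' bond is then cut to the iodoflavone 4 and the arylboronate 8. Joining two finished flavones is kept in reserve. It would be just as hindered, would need both partners to be elaborate, and would require C8 halogenation of an apigenin ether. With the cut chosen here, the boron partner is a small phloroglucinol derivative that can be used in excess against protodeboronation. The more valuable flavone is the iodide, the partner best suited to oxidative addition at a hindered carbon. The forward coupling is the hardest intermolecular step of the route and calls for a bulky, electron-rich phosphine on palladium.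

**4 from 3, 3 from 2, 2 from 1.** Two O-benzyl bonds and the C6–I bond are cut back to acacetin 1. The order is fixed by regiochemistry: with the 5-hydroxyl free, iodination goes ortho to it at C6, whereas a fully alkylated ring would react at C8. Hence 7-O-benzylation, iodination, then 5-O-benzylation.

**8 from 6 (through 7), and 6 from 5.** The C–B bond is cut to the aryllithium 7, which comes from directed ortho-metalation of the methoxymethyl ether 6 of the purchasable phenol 5. The methoxymethyl group has two jobs. It is the strongest director on the ring, steering lithiation to the carbon between it and a benzyloxy group, and it marks the one oxygen that is later set free for the tether.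

## Roads not taken

**Alternative 1:** The cut removes the two peri oxygens. The C5–O and C5''–O bonds would be made last on the 5,5''-dideoxy biflavone triacetate A2 by carbonyl-directed C–H oxygenation with [RuCl2(p-cymene)]2 and K2S2O8 in trifluoroacetic acid and its anhydride. This would give the triacetate A1, which mild methanolysis would convert into 19.
- Merits: in A2, C6 has only one oxygenated neighbour, so the biaryl junction carries three ortho substituents instead of four. No 5-O protecting groups are needed, and the new hydroxyls are formed already chelated to the carbonyls, which shields them from over-oxidation. On coupling sterics and protecting-group count this road is better than the chosen one.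
- Weak points: C5–H of the acacetin half lies between C4a and the aryl-bearing C6, so the ruthenacycle must form beside a twisted, ortho-substituted aryl group. C5''–H is unhindered, so the two sites will react at different rates, and both must go to completion in one molecule at the last stage. Persulfate in strong acid is also an oxidant for the 4'-methoxyphenyl ring, and the acetates may exchange in that medium. The 5-deoxy flavone partners are not cheaper than acacetin, and without a 5-hydroxyl electrophilic halogenation of a 7-oxygenated flavone favours C8, so the C6-functionalised partner is harder to reach.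
- Comparison: the chosen plan buys every ring-A oxygen in 1 and 5, and its demanding closure is intramolecular with the position fixed by connectivity. It pays for this with the tetra-ortho coupling of step 6.

**Alternative 2:** The cut takes ring A of the apigenin half apart into 3-ethoxycyclobut-2-en-1-one A5 and the aryl triisopropylsiloxyalkyne A4. Heating them would give, by vinylketene formation, [2+2] addition, ring opening and 6π closure, the biphenylol A3 with C8''–C8a'' and C6''–C7'' newly formed.
- Merits: the hindered axis is already present as the aryl–alkyne bond of A4, so no tetra-ortho cross-coupling is needed at all. On the hardest bond of the molecule this is a better answer than the chosen plan. The three oxygens of the new ring emerge differentiated (free hydroxyl on C8a'', silyl ether on C7'', ethyl ether on C5''), with C4a'' open next to the free hydroxyl.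
- Weak points: after A3 neither chromone exists. The acacetin pyranone has to be built on the first ring and the apigenin pyranone on the new one, so acacetin 1 cannot be bought in and the route roughly doubles in length. The C5'' oxygen arrives as an ethyl ether that must later be removed beside the 4'-methyl ether. A4 must be made by silylation of an ynolate from a 2,6-dialkoxyarylacetic ester, is acid-sensitive, and is a bulky partner for the vinylketene.
- Comparison: the chosen plan is shorter and convergent and keeps protecting-group logic simple, but it has to carry the risk of step 6 that this road avoids.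

**Alternative 3:** The cut is C4a''–C5''. Mg(OMe)2 in methanol would fold the β-keto ester side chain of the 2,6-disubstituted 4-pyranone A7 by Claisen condensation of the pyranone carbon onto the ester, closing ring A as the 5,7-dihydroxychromone A6.
- Merits: the closure is biomimetic, delivers both ring-A hydroxyls free, already has the apigenin pyranone in place, and needs no biaryl coupling. In that last respect it matches Alternative 2 and beats the chosen plan.
- Weak points: in A7 the methine between the pyranone and the ketone carries the 2,6-bis(benzyloxy)aryl group, and building this crowded, doubly activated centre has no close model. Methoxide can add to 4-pyranones and open them, so other foldings of the chain are possible. A6 then needs its two new hydroxyls protected, the allyl ether removed, and the whole acacetin pyranone constructed on the first ring, again without use of 1.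
- Comparison: the chosen plan relies on known operations throughout and reaches 19 in twelve steps. Its price is the hindered coupling.

Key step: step 11

## Route

Assumption: since no configuration is specified at the C6–C8'' axis, every biaryl from 9 onward is planned as the racemate; 1, 5 and 11 are taken as purchasable.

Step 1
Reactants: 1 acacetin (5,7-dihydroxy-2-(4-methoxyphenyl)-4H-chromen-4-one)
Product: 2 7-(benzyloxy)-5-hydroxy-2-(4-methoxyphenyl)-4H-chromen-4-one
Conditions: BnBr (1.1 equiv), K2CO3, DMF, rt
Reagents that add atoms: benzyl bromide, BrCc1ccccc1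
Why: Williamson etherification; the 5-hydroxyl is hydrogen-bonded to the C4 carbonyl and much less acidic and nucleophilic than the 7-hydroxyl, so one equivalent of bromide should alkylate O7 only.

Step 2
Reactants: 2 7-(benzyloxy)-5-hydroxy-2-(4-methoxyphenyl)-4H-chromen-4-one
Product: 3 7-(benzyloxy)-5-hydroxy-6-iodo-2-(4-methoxyphenyl)-4H-chromen-4-one
Conditions: BnMe3N+ ICl2−, CaCO3, CH2Cl2/MeOH, rt
Reagents that add atoms: benzyltrimethylammonium dichloroiodate, C[N+](C)(C)Cc1ccccc1.Cl[I-]Cl
Why: Electrophilic aromatic iodination; with the 5-hydroxyl free, 5,7-dioxygenated flavones are iodinated by this reagent ortho to the free phenol at C6, whereas a fully alkylated ring reacts at C8, which is why iodination comes before the second benzylation.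

Step 3
Reactants: 3 7-(benzyloxy)-5-hydroxy-6-iodo-2-(4-methoxyphenyl)-4H-chromen-4-one
Product: 4 5,7-bis(benzyloxy)-6-iodo-2-(4-methoxyphenyl)-4H-chromen-4-one
Conditions: BnBr (excess), K2CO3, DMF, 70 °C
Reagents that add atoms: benzyl bromide, BrCc1ccccc1
Why: Williamson etherification of the chelated 5-hydroxyl, which needs heat and excess bromide; capping it keeps a phenoxide out of the coupling and of the later conjugate addition.

Step 4
Reactants: 5 3,5-bis(benzyloxy)phenol
Product: 6 1,3-bis(benzyloxy)-5-(methoxymethoxy)benzene
Conditions: MOMCl, iPr2NEt, CH2Cl2, 0 °C to rt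
Reagents that add atoms: chloromethyl methyl ether, COCCl
Why: O-alkylation of the phenol to the methoxymethyl acetal; this group is the strongest ortho-director on the ring and the only one later removed by mild acid.

Step 5
Reactants: 6 1,3-bis(benzyloxy)-5-(methoxymethoxy)benzene
Product: 8 2-[2,4-bis(benzyloxy)-6-(methoxymethoxy)phenyl]-4,4,5,5-tetramethyl-1,3,2-dioxaborolane, via aryllithium 7 (not isolated)
Conditions: n-BuLi, THF, 0 °C; iPrOBpin, −78 °C to rt; H2O
Reagents that add atoms: 2-isopropoxy-4,4,5,5-tetramethyl-1,3,2-dioxaborolane, CC(C)OB1OC(C)(C)C(C)(C)O1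
Why: Directed ortho-metalation followed by borylation; the chelating methoxymethoxy group and a flanking benzyloxy group cooperate to place lithium on the carbon between them (two equivalent sites), and the pinacol ester is chosen as the storable form of a boronic acid prone to protodeboronation.

Step 6
Reactants: 4 5,7-bis(benzyloxy)-6-iodo-2-(4-methoxyphenyl)-4H-chromen-4-one; 8 2-[2,4-bis(benzyloxy)-6-(methoxymethoxy)phenyl]-4,4,5,5-tetramethyl-1,3,2-dioxaborolane (2 equiv)
Product: 9 5,7-bis(benzyloxy)-6-[2,4-bis(benzyloxy)-6-(methoxymethoxy)phenyl]-2-(4-methoxyphenyl)-4H-chromen-4-one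
Conditions: Pd(OAc)2 (10 mol %), SPhos (20 mol %), K3PO4, toluene/H2O, 100 °C
Reagents that add atoms: none
Why: Suzuki–Miyaura coupling forming C6–C8''; zerovalent palladium carrying the bulky, electron-rich SPhos ligand is an established system for tetra-ortho-substituted biaryls, the iodide eases oxidative addition at the hindered carbon, and excess 8 offsets protodeboronation.

Step 7
Reactants: 9 5,7-bis(benzyloxy)-6-[2,4-bis(benzyloxy)-6-(methoxymethoxy)phenyl]-2-(4-methoxyphenyl)-4H-chromen-4-one
Product: 10 5,7-bis(benzyloxy)-6-[2,4-bis(benzyloxy)-6-hydroxyphenyl]-2-(4-methoxyphenyl)-4H-chromen-4-one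
Conditions: HCl (2 M aq), THF/MeOH, 40 °C
Reagents that add atoms: none
Why: Acid-catalysed acetal cleavage; dilute acid at mild temperature removes the methoxymethyl group while benzyl ethers and the chromone persist, and any loss of the peri 5-O-benzyl group would only expose a chelated, unreactive phenol.

Step 8
Reactants: 11 1-(benzyloxy)-4-ethynylbenzene
Product: 13 ethyl 3-[4-(benzyloxy)phenyl]prop-2-ynoate, via lithium acetylide 12 (not isolated)
Conditions: n-BuLi, THF, −78 °C; ClCO2Et, −78 °C to rt
Reagents that add atoms: ethyl chloroformate, CCOC(=O)Cl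
Why: Deprotonation of the terminal alkyne and acylation of the acetylide with a chloroformate, a standard route to arylpropiolates.

Step 9
Reactants: 10 5,7-bis(benzyloxy)-6-[2,4-bis(benzyloxy)-6-hydroxyphenyl]-2-(4-methoxyphenyl)-4H-chromen-4-one; 13 ethyl 3-[4-(benzyloxy)phenyl]prop-2-ynoate (1.5 equiv)
Product: 14 ethyl (2Z)-3-{2-[5,7-bis(benzyloxy)-2-(4-methoxyphenyl)-4-oxo-4H-chromen-6-yl]-3,5-bis(benzyloxy)phenoxy}-3-[4-(benzyloxy)phenyl]prop-2-enoate
Conditions: Cs2CO3 (0.3 equiv), DMF, 70 °C
Reagents that add atoms: none
Why: Oxa-Michael addition of the single free phenoxide to the β-carbon of the alkynoate forms O1''–C2''; anti addition of oxygen and proton places the aryloxy group cis to the ester, which is the Z isomer.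

Step 10
Reactants: 14 ethyl (2Z)-3-{2-[5,7-bis(benzyloxy)-2-(4-methoxyphenyl)-4-oxo-4H-chromen-6-yl]-3,5-bis(benzyloxy)phenoxy}-3-[4-(benzyloxy)phenyl]prop-2-enoate
Product: 16 (2Z)-3-{2-[5,7-bis(benzyloxy)-2-(4-methoxyphenyl)-4-oxo-4H-chromen-6-yl]-3,5-bis(benzyloxy)phenoxy}-3-[4-(benzyloxy)phenyl]prop-2-enoic acid, via lithium carboxylate 15 (not isolated)
Conditions: LiOH·H2O, THF/MeOH/H2O, rt; then 1 M HCl, 0 °C, to pH 3
Reagents that add atoms: lithium hydroxide, [Li+].[OH-]
Why: Ester saponification by acyl–oxygen cleavage; the carboxylate formed is inert to conjugate displacement of the aryloxy group, and cold, brief acidification avoids hydrolysis of the enol ether and decarboxylation.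

Step 11
Reactants: 16 (2Z)-3-{2-[5,7-bis(benzyloxy)-2-(4-methoxyphenyl)-4-oxo-4H-chromen-6-yl]-3,5-bis(benzyloxy)phenoxy}-3-[4-(benzyloxy)phenyl]prop-2-enoic acid
Product: 18 5,7-bis(benzyloxy)-6-{5,7-bis(benzyloxy)-2-[4-(benzyloxy)phenyl]-4-oxo-4H-chromen-8-yl}-2-(4-methoxyphenyl)-4H-chromen-4-one, via mixed trifluoroacetic anhydride 17 (not isolated)
Conditions: TFAA (3 equiv), CH2Cl2, 0 °C to rt
Reagents that add atoms: none
Why: Trifluoroacetic anhydride converts acid 16 into the mixed anhydride 17, which ionises, helped by the trifluoroacetic acid released, toward an acylium ion stabilised by the β-aryloxy and β-aryl groups. Its acyl carbon is attacked by C4a'' of ring A, a carbon ortho to O1'' and to the C5'' benzyloxy group and para to the C7'' benzyloxy group, and loss of a proton from the arenium ion restores the arene and leaves the new C4''–C4a'' bond. The closest known reaction type is the intramolecular Friedel–Crafts acylation of 3-aryloxycinnamic acids, the Ruhemann-type flavone closure. Ring C of the apigenin half closes as a six-membered ring, 6-exo with respect to the acyl C=O, by electrophilic aromatic substitution. No stereocentre is formed and the hindered axis stays racemic. The selectivity needed is C4a'' over the equally electron-rich C6'': the tether through O1'' reaches only the ortho carbons of C8a'', and of these C8'' is the quaternary axis carbon, so C6'' cannot be reached. The Z geometry holds the 4-benzyloxyphenyl ring trans to the acyl group, so closure onto that ring to an indenone is not available to this isomer. The anhydrous, weakly acidic medium should spare the five benzyl ethers, the methyl ether and the acacetin chromone.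

Step 12
Reactants: 18 5,7-bis(benzyloxy)-6-{5,7-bis(benzyloxy)-2-[4-(benzyloxy)phenyl]-4-oxo-4H-chromen-8-yl}-2-(4-methoxyphenyl)-4H-chromen-4-one
Product: 19 5,7-dihydroxy-6-[5,7-dihydroxy-2-(4-hydroxyphenyl)-4-oxo-4H-chromen-8-yl]-2-(4-methoxyphenyl)-4H-chromen-4-one
Conditions: H2 (1 atm), 10% Pd/C, THF/MeOH, rt
Reagents that add atoms: none
Why: Catalytic hydrogenolysis of the five benzyl aryl ethers; the aryl methyl ether is inert, and the C2=C3 bonds, being vinylogous esters conjugated to aryl groups, should resist reduction at ambient pressure.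

## Compound list

1 | acacetin, 5,7-dihydroxy-2-(4-methoxyphenyl)-4H-chromen-4-one | COc1ccc(-c2cc(=O)c3c(O)cc(O)cc3o2)cc1 | starting material
2 | 7-(benzyloxy)-5-hydroxy-2-(4-methoxyphenyl)-4H-chromen-4-one | COc1ccc(-c2cc(=O)c3c(O)cc(OCc4ccccc4)cc3o2)cc1 | intermediate
3 | 7-(benzyloxy)-5-hydroxy-6-iodo-2-(4-methoxyphenyl)-4H-chromen-4-one | COc1ccc(-c2cc(=O)c3c(O)c(I)c(OCc4ccccc4)cc3o2)cc1 | intermediate
4 | 5,7-bis(benzyloxy)-6-iodo-2-(4-methoxyphenyl)-4H-chromen-4-one | COc1ccc(-c2cc(=O)c3c(OCc4ccccc4)c(I)c(OCc4ccccc4)cc3o2)cc1 | intermediate
5 | 3,5-bis(benzyloxy)phenol | Oc1cc(OCc2ccccc2)cc(OCc2ccccc2)c1 | starting material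
6 | 1,3-bis(benzyloxy)-5-(methoxymethoxy)benzene | COCOc1cc(OCc2ccccc2)cc(OCc2ccccc2)c1 | intermediate
7 | [2,4-bis(benzyloxy)-6-(methoxymethoxy)phenyl]lithium (not isolated) | [Li]c1c(OCOC)cc(OCc2ccccc2)cc1OCc1ccccc1 | intermediate
8 | 2-[2,4-bis(benzyloxy)-6-(methoxymethoxy)phenyl]-4,4,5,5-tetramethyl-1,3,2-dioxaborolane | COCOc1cc(OCc2ccccc2)cc(OCc2ccccc2)c1B1OC(C)(C)C(C)(C)O1 | intermediate
9 | 5,7-bis(benzyloxy)-6-[2,4-bis(benzyloxy)-6-(methoxymethoxy)phenyl]-2-(4-methoxyphenyl)-4H-chromen-4-one (racemic axis) | COc1ccc(-c2cc(=O)c3c(OCc4ccccc4)c(-c4c(OCOC)cc(OCc5ccccc5)cc4OCc4ccccc4)c(OCc4ccccc4)cc3o2)cc1 | intermediate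
10 | 5,7-bis(benzyloxy)-6-[2,4-bis(benzyloxy)-6-hydroxyphenyl]-2-(4-methoxyphenyl)-4H-chromen-4-one (racemic axis) | COc1ccc(-c2cc(=O)c3c(OCc4ccccc4)c(-c4c(O)cc(OCc5ccccc5)cc4OCc4ccccc4)c(OCc4ccccc4)cc3o2)cc1 | intermediate
11 | 1-(benzyloxy)-4-ethynylbenzene | C#Cc1ccc(OCc2ccccc2)cc1 | starting material
12 | {[4-(benzyloxy)phenyl]ethynyl}lithium (not isolated) | [Li]C#Cc1ccc(OCc2ccccc2)cc1 | intermediate
13 | ethyl 3-[4-(benzyloxy)phenyl]prop-2-ynoate | CCOC(=O)C#Cc1ccc(OCc2ccccc2)cc1 | intermediate
14 | ethyl (2Z)-3-{2-[5,7-bis(benzyloxy)-2-(4-methoxyphenyl)-4-oxo-4H-chromen-6-yl]-3,5-bis(benzyloxy)phenoxy}-3-[4-(benzyloxy)phenyl]prop-2-enoate (racemic axis) | COc1ccc(-c2cc(=O)c3c(OCc4ccccc4)c(-c4c(O/C(=C\C(=O)OCC)c5ccc(OCc6ccccc6)cc5)cc(OCc5ccccc5)cc4OCc4ccccc4)c(OCc4ccccc4)cc3o2)cc1 | intermediate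
15 | lithium (2Z)-3-{2-[5,7-bis(benzyloxy)-2-(4-methoxyphenyl)-4-oxo-4H-chromen-6-yl]-3,5-bis(benzyloxy)phenoxy}-3-[4-(benzyloxy)phenyl]prop-2-enoate (not isolated) | [Li+].COc1ccc(-c2cc(=O)c3c(OCc4ccccc4)c(-c4c(O/C(=C\C(=O)[O-])c5ccc(OCc6ccccc6)cc5)cc(OCc5ccccc5)cc4OCc4ccccc4)c(OCc4ccccc4)cc3o2)cc1 | intermediate
16 | (2Z)-3-{2-[5,7-bis(benzyloxy)-2-(4-methoxyphenyl)-4-oxo-4H-chromen-6-yl]-3,5-bis(benzyloxy)phenoxy}-3-[4-(benzyloxy)phenyl]prop-2-enoic acid (racemic axis) | COc1ccc(-c2cc(=O)c3c(OCc4ccccc4)c(-c4c(O/C(=C\C(=O)O)c5ccc(OCc6ccccc6)cc5)cc(OCc5ccccc5)cc4OCc4ccccc4)c(OCc4ccccc4)cc3o2)cc1 | intermediate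
17 | mixed anhydride of acid 16 with trifluoroacetic acid, (2Z)-configured (not isolated) | COc1ccc(-c2cc(=O)c3c(OCc4ccccc4)c(-c4c(O/C(=C\C(=O)OC(=O)C(F)(F)F)c5ccc(OCc6ccccc6)cc5)cc(OCc5ccccc5)cc4OCc4ccccc4)c(OCc4ccccc4)cc3o2)cc1 | intermediate
18 | 5,7-bis(benzyloxy)-6-{5,7-bis(benzyloxy)-2-[4-(benzyloxy)phenyl]-4-oxo-4H-chromen-8-yl}-2-(4-methoxyphenyl)-4H-chromen-4-one (racemic axis) | COc1ccc(-c2cc(=O)c3c(OCc4ccccc4)c(-c4c(OCc5ccccc5)cc(OCc5ccccc5)c5c(=O)cc(-c6ccc(OCc7ccccc7)cc6)oc45)c(OCc4ccccc4)cc3o2)cc1 | intermediate
19 | 5,7-dihydroxy-6-[5,7-dihydroxy-2-(4-hydroxyphenyl)-4-oxo-4H-chromen-8-yl]-2-(4-methoxyphenyl)-4H-chromen-4-one | COc1ccc(-c2cc(=O)c3c(O)c(-c4c(O)cc(O)c5c(=O)cc(-c6ccc(O)cc6)oc45)c(O)cc3o2)cc1 | target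

## Step count and least certain steps

Total: 12 steps. Longest linear sequence: 9 steps (from 1 through steps 1, 2, 3, 6, 7, 9, 10, 11 and 12).

**Step 11 (key step).** The most likely failure is incomplete closure. The carbonyl of the mixed anhydride 17 is deactivated by push–pull donation from the β-aryloxy and β-(4-benzyloxyphenyl) groups, so ionisation may be slow. Prolonged contact with the acid formed can then protonate the enol ether at carbon, scramble the double-bond geometry and strip the acid-labile peri benzyl ethers. The last of these is harmless, since step 12 removes them anyway. A trace of triflic acid is the first adjustment.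

The fallback abandons the ring closure and brings the apigenin pyranone in ready-made. From 4, borylation with pinacolborane (PdCl2(dppf), Et3N, dioxane, 80 °C) would give 5,7-bis(benzyloxy)-2-(4-methoxyphenyl)-6-(4,4,5,5-tetramethyl-1,3,2-dioxaborolan-2-yl)-4H-chromen-4-one F1. Commercial apigenin would be perbenzylated (BnBr, K2CO3, DMF, 80 °C) to 5,7-bis(benzyloxy)-2-[4-(benzyloxy)phenyl]-4H-chromen-4-one F2. Iodination of this fully alkylated ring (N-iodosuccinimide, catalytic trifluoroacetic acid, CH2Cl2) goes to C8 and would give 5,7-bis(benzyloxy)-2-[4-(benzyloxy)phenyl]-8-iodo-4H-chromen-4-one F3. Coupling of F1 with F3 under the catalyst system of step 6 rejoins the route at 18.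

**Step 6.** The risk is slow transmetalation at a junction flanked by four oxygens, with protodeboronation of 8 and hydrodeiodination of 4 overtaking the coupling.

The fallback changes the organometallic partner. Starting from 6, the aryllithium 7 is generated as in step 5 and transmetalated with ZnCl2 to chloro[2,4-bis(benzyloxy)-6-(methoxymethoxy)phenyl]zinc F4, which cannot protodeboronate and tolerates the chromone carbonyl. Negishi coupling of F4 with 4 (Pd2(dba)3, RuPhos, THF/NMP, 70 °C), a combination suited to tetra-ortho-substituted biaryls, returns to the route at 9.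

**Step 5.** Lithiation may stray to the carbon between the two benzyloxy groups, or to a benzylic CH2 followed by Wittig rearrangement. Either erodes the regiochemical purity of 8.

The fallback fixes the position through the phenol instead of through metalation, starting from 5:
- Magnesium-mediated ortho-formylation (MgCl2, Et3N, paraformaldehyde, MeCN, reflux) can only give 2,4-bis(benzyloxy)-6-hydroxybenzaldehyde F5, since both ortho positions are equivalent.
- Methoxymethylation (MOMCl, iPr2NEt) gives 2,4-bis(benzyloxy)-6-(methoxymethoxy)benzaldehyde F6.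
- Dakin-type oxidation with mCPBA leads through 2,4-bis(benzyloxy)-6-(methoxymethoxy)phenyl formate F7 to 2,4-bis(benzyloxy)-6-(methoxymethoxy)phenol F8 after methanolysis (K2CO3, MeOH).
- Triflation (Tf2O, pyridine) gives 2,4-bis(benzyloxy)-6-(methoxymethoxy)phenyl trifluoromethanesulfonate F9.
- Miyaura borylation (bis(pinacolato)diboron, PdCl2(dppf), KOAc, dioxane, 90 °C) comes back to the route at 8.

**Step 9.** The conjugate addition may be sluggish, because the alkynoate is deactivated by its para-benzyloxy group and the phenol sits next to the axis. Longer heating with base invites reversible addition and erosion of the Z geometry. The E isomer could close directly only onto the 4-benzyloxyphenyl ring, at a carbon meta to its oxygen.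

The fallback replaces conjugate addition by a metal-catalysed C–O coupling with defined geometry. From 13, anti hydroiodination (NaI, AcOH, 70 °C) would give ethyl (2Z)-3-[4-(benzyloxy)phenyl]-3-iodoprop-2-enoate F10. Ullmann-type O-vinylation of 10 with F10 (CuI, N,N-dimethylglycine, Cs2CO3, dioxane, 90 °C), which proceeds with retention at the vinyl carbon, returns to the route at 14.

## Further compounds

F1 | step 11 | 5,7-bis(benzyloxy)-2-(4-methoxyphenyl)-6-(4,4,5,5-tetramethyl-1,3,2-dioxaborolan-2-yl)-4H-chromen-4-one | COc1ccc(-c2cc(=O)c3c(OCc4ccccc4)c(B4OC(C)(C)C(C)(C)O4)c(OCc4ccccc4)cc3o2)cc1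
F2 | step 11 | 5,7-bis(benzyloxy)-2-[4-(benzyloxy)phenyl]-4H-chromen-4-one | O=c1cc(-c2ccc(OCc3ccccc3)cc2)oc2cc(OCc3ccccc3)cc(OCc3ccccc3)c12
F3 | step 11 | 5,7-bis(benzyloxy)-2-[4-(benzyloxy)phenyl]-8-iodo-4H-chromen-4-one | O=c1cc(-c2ccc(OCc3ccccc3)cc2)oc2c(I)c(OCc3ccccc3)cc(OCc3ccccc3)c12
F4 | step 6 | chloro[2,4-bis(benzyloxy)-6-(methoxymethoxy)phenyl]zinc | COCOc1cc(OCc2ccccc2)cc(OCc2ccccc2)c1[Zn]Cl
F5 | step 5 | 2,4-bis(benzyloxy)-6-hydroxybenzaldehyde | O=Cc1c(O)cc(OCc2ccccc2)cc1OCc1ccccc1
F6 | step 5 | 2,4-bis(benzyloxy)-6-(methoxymethoxy)benzaldehyde | COCOc1cc(OCc2ccccc2)cc(OCc2ccccc2)c1C=O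
F7 | step 5 | 2,4-bis(benzyloxy)-6-(methoxymethoxy)phenyl formate | COCOc1cc(OCc2ccccc2)cc(OCc2ccccc2)c1OC=O
F8 | step 5 | 2,4-bis(benzyloxy)-6-(methoxymethoxy)phenol | COCOc1cc(OCc2ccccc2)cc(OCc2ccccc2)c1O
F9 | step 5 | 2,4-bis(benzyloxy)-6-(methoxymethoxy)phenyl trifluoromethanesulfonate | COCOc1cc(OCc2ccccc2)cc(OCc2ccccc2)c1OS(=O)(=O)C(F)(F)F
F10 | step 9 | ethyl (2Z)-3-[4-(benzyloxy)phenyl]-3-iodoprop-2-enoate | CCOC(=O)/C=C(\I)c1ccc(OCc2ccccc2)cc1
A1 | alternative 1 | 7,7'',4'''-tri-O-acetate of the target | COc1ccc(-c2cc(=O)c3c(O)c(-c4c(OC(C)=O)cc(O)c5c(=O)cc(-c6ccc(OC(C)=O)cc6)oc45)c(OC(C)=O)cc3o2)cc1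
A2 | alternative 1 | 5,5''-dideoxy analogue of the target as its 7,7'',4'''-triacetate | COc1ccc(-c2cc(=O)c3cc(-c4c(OC(C)=O)ccc5c(=O)cc(-c6ccc(OC(C)=O)cc6)oc45)c(OC(C)=O)cc3o2)cc1
A3 | alternative 2 | 2',6'-bis(benzyloxy)-4-ethoxy-4'-(methoxymethoxy)-6-[(triisopropylsilyl)oxy]biphenyl-2-ol | CCOc1cc(O)c(-c2c(OCc3ccccc3)cc(OCOC)cc2OCc2ccccc2)c(O[Si](C(C)C)(C(C)C)C(C)C)c1
A4 | alternative 2 | ({[2,6-bis(benzyloxy)-4-(methoxymethoxy)phenyl]ethynyl}oxy)triisopropylsilane | COCOc1cc(OCc2ccccc2)c(C#CO[Si](C(C)C)(C(C)C)C(C)C)c(OCc2ccccc2)c1
A5 | alternative 2 | 3-ethoxycyclobut-2-en-1-one | CCOC1=CC(=O)C1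
A6 | alternative 3 | 8-[4-(allyloxy)-2,6-bis(benzyloxy)phenyl]-2-[4-(benzyloxy)phenyl]-5,7-dihydroxy-4H-chromen-4-one | O=c1cc(-c2ccc(OCc3ccccc3)cc2)oc2c(-c3c(OCc4ccccc4)cc(OCC=C)cc3OCc3ccccc3)c(O)cc(O)c12
A7 | alternative 3 | methyl 4-[4-(allyloxy)-2,6-bis(benzyloxy)phenyl]-4-{6-[4-(benzyloxy)phenyl]-4-oxo-4H-pyran-2-yl}-3-oxobutanoate (racemic) | COC(=O)CC(=O)C(c1cc(=O)cc(-c2ccc(OCc3ccccc3)cc2)o1)c1c(OCc2ccccc2)cc(OCC=C)cc1OCc1ccccc1
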